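The target is read as a 2',6'-dihydroxychalcone whose enone is stored as the O1–C2 bond of ring C of naringenin, and whose hydroxydihydropyran is traced back through a chromene to a 7-O-(1,1-dimethylpropargyl) ether. Heating the 5,4'-diacetate of this ether forms the aryl C–C bond and closes the 2H-pyran in one operation. The step exploits that chroman O1 (on C8a) lies para to the acyl-bearing C6 of the benzo ring, flanked by C5-OH and C7-OH: the carbons next to C8a (C4a, C8) are equivalent, so migration to flavanone C6 or C8 gives the same chalcone once ring C is opened. Asymmetric epoxidation and benzylic hydrogenolysis then set C3.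

Key step: step 3

Remark on the chemistry: naringenin is taken as the racemate. Flavanone C2 is left undefined in every intermediate, so compounds 13 to 18 are pairs of C2 epimers, and this centre disappears in step 9. Steps 3 and 4 are one flask operation that gives two regioisomers. The pairs 5/6 and 7/8 are likewise run on the mixture, or on the separated isomers if characterisation is wanted. The oxiranes 13 and 14 are only filtered through base-washed silica and used at once. Enantiopurity is best assayed on 19, where C2 no longer complicates the analysis.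

Step 1
Reactants: 1 naringenin; 2 (3-chloro-3-methylbut-1-yne)
Product: 3 7-O-(1,1-dimethylpropargyl)naringenin
Conditions: 2 (1.1 equiv), CuCl2·2H2O (1 mol %), DBU (1.1 equiv), MeCN, 0 °C
Reagents that add atoms: 3-chloro-3-methylbut-1-yne (compound 2), CC(C)(Cl)C#C
Why: Copper-catalysed propargylic etherification of a phenoxide with a tertiary propargylic chloride: with about one equivalent of DBU only the 7-OH is ionised, because it is para to the C4 carbonyl and much more acidic than the chelated 5-OH or the ordinary 4'-OH, and the low temperature keeps ring C closed.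

Step 2
Reactants: 3 7-O-(1,1-dimethylpropargyl)naringenin
Product: 4 7-O-(1,1-dimethylpropargyl)naringenin 5,4'-diacetate
Conditions: Ac2O (3 equiv), pyridine, DMAP (cat.), CH2Cl2, 0 °C → rt
Reagents that add atoms: acetic anhydride, CC(=O)OC(C)=O
Why: DMAP-catalysed O-acetylation of phenols caps the hydrogen-bonded 5-OH and the 4'-OH, so that O7 will be the only free phenolic oxygen beside the allene in step 3 and no free phenol meets the later oxidant, while the tertiary propargyl ether and the alkyne are inert to Ac2O and pyridine.

Step 3
Reactants: 4 7-O-(1,1-dimethylpropargyl)naringenin 5,4'-diacetate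
Product: 8 linear pyranoflavanone diacetate, via 6-allenyl dienone 5 (not isolated), via 6-allenyl phenol 6 (not isolated), via 6-ylidene quinone methide 7 (not isolated)
Conditions: 1,2-dichlorobenzene (0.05 M), Ar, 180 °C
Reagents that add atoms: none
Why: Heating triggers a [3,3] sigmatropic shift of the aryl propargyl ether (propargyl Claisen rearrangement) that breaks O7–CMe2 and joins C6 to the alkyne terminus (dienone 5); enolisation gives allenyl phenol 6, a 1,5-hydrogen shift from O7–H to the central allene carbon gives the o-quinone methide 7 with its vinyl group turned toward C7=O, and this closes to the chromene. The closest known reaction type is the thermal conversion of aryl 1,1-dimethylpropargyl ethers into 2,2-dimethyl-2H-chromenes, which is established for 7-O-propargylated flavonoids and is helped by the gem-dimethyl group and by the carbonyl para to O7. The 2H-pyran is closed by a thermally allowed disrotatory oxa-6π electrocyclisation of the 1-oxatriene O7=C7–C6=CH–CH=CMe2, in which O7 bonds to CMe2 again (formally a 6-endo closure onto the allene). No stereocentre is formed, and the racemic C2 is a spectator. The selectivity that matters is closure through O7 and never through O5, which the 5-acetate secures because O7 is then the only free oxygen ortho to the allene; the C6 versus C8 choice of the [3,3] shift needs no control, since both chromenes give one chalcone in step 9. Neutral, base-free heating is chosen so that the base-promoted 5-exo closure to a benzofuran and any acetate transfer are not expected to compete.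

Step 4
Reactants: 4 7-O-(1,1-dimethylpropargyl)naringenin 5,4'-diacetate
Product: 12 angular pyranoflavanone diacetate, via 8-allenyl dienone 9 (not isolated), via 8-allenyl phenol 10 (not isolated), via 8-ylidene quinone methide 11 (not isolated)
Conditions: same flask as step 3: 1,2-dichlorobenzene (0.05 M), Ar, 180 °C
Reagents that add atoms: none
Why: The same propargyl Claisen rearrangement, 1,5-hydrogen shift and oxa-6π electrocyclisation as in step 3, with the [3,3] shift directed to C8, the other free carbon ortho to O7; the product is a regioisomer of 8 that converges with it in step 9, so the ratio of the two needs no control.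

Step 5
Reactants: 8 linear pyranoflavanone diacetate
Product: 13 linear chromene oxide (both oxirane carbons R)
Conditions: (R,R)-(salen)MnCl [salen = N,N'-bis(3,5-di-tert-butylsalicylidene)cyclohexane-1,2-diamine dianion] (5 mol %), mCPBA (2 equiv), NMO (5 equiv), CH2Cl2, −78 °C; cold aq. NaHCO3/Na2S2O3
Reagents that add atoms: mCPBA (3-chloroperoxybenzoic acid), O=C(OO)c1cccc(Cl)c1
Why: Jacobsen–Katsuki epoxidation, for which cis olefins conjugated to an arene, and 2,2-dimethylchromenes in particular, are the best substrate class: the oxo-manganese salen species from the (R,R) complex should deliver oxygen to the face that gives the (R,R)-oxirane, and the anhydrous mCPBA/NMO protocol at −78 °C leaves the aryl acetates and the ketone alone.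

Step 6
Reactants: 12 angular pyranoflavanone diacetate
Product: 14 angular chromene oxide (both oxirane carbons R)
Conditions: (R,R)-(salen)MnCl (5 mol %), mCPBA (2 equiv), NMO (5 equiv), CH2Cl2, −78 °C; cold aq. NaHCO3/Na2S2O3
Reagents that add atoms: mCPBA (3-chloroperoxybenzoic acid), O=C(OO)c1cccc(Cl)c1
Why: The same Jacobsen–Katsuki epoxidation on the regioisomeric cis chromene olefin, where the catalyst again controls the face and should give the (R,R)-oxirane, that is the same absolute configuration at the carbon next to CMe2 as in 13.

Step 7
Reactants: 13 linear chromene oxide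
Product: 15 linear (R)-hydroxydihydropyranoflavanone diacetate
Conditions: H2 (1 atm), 10% Pd/C, solid NaHCO3, EtOAc, rt
Reagents that add atoms: none
Why: Palladium-catalysed hydrogenolysis of a benzylic C–O bond cleaves only the strained benzylic C–O bond of the aryl oxirane, so the oxygen stays on the carbon next to CMe2 with its R configuration untouched, and at 1 atm in a neutral medium the deactivated aryl ketone, the acetates and the flavanone O1–C2 bond are not expected to react.

Step 8
Reactants: 14 angular chromene oxide
Product: 16 angular (R)-hydroxydihydropyranoflavanone diacetate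
Conditions: H2 (1 atm), 10% Pd/C, solid NaHCO3, EtOAc, rt
Reagents that add atoms: none
Why: The same benzylic C–O hydrogenolysis of an aryl oxirane, which removes only the oxygen bond at the benzylic carbon and leaves the R carbinol next to CMe2 as it was set in step 6.

Step 9
Reactants: 15 linear (R)-hydroxydihydropyranoflavanone diacetate; 16 angular (R)-hydroxydihydropyranoflavanone diacetate
Product: 19 target chalcone CNP0300839.1, via linear free flavanone 17 (not isolated), via angular free flavanone 18 (not isolated)
Conditions: KOH (30% aq., large excess), MeOH, Ar, rt → 50 °C; then poured into ice-cold 2 M HCl (pH 3), EtOAc, kept cold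
Reagents that add atoms: none
Why: Ester saponification followed by E1cB retro-oxa-Michael opening of 5-hydroxyflavanones, the known alkaline route from such flavanones to 2',6'-dihydroxychalcones: hydroxide strips both acetates to give 17 and 18, the enolate at the ring C methylene of each expels the O1 phenoxide, and both converge on one delocalised chalcone phenolate with the thermodynamically preferred E enone, while the carbinol centre is not enolisable and stays R.

Compound list
1 | naringenin, racemic 5,7-dihydroxy-2-(4-hydroxyphenyl)chroman-4-one | O=C1CC(c2ccc(O)cc2)Oc2cc(O)cc(O)c12 | starting material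
2 | 3-chloro-3-methylbut-1-yne | CC(C)(Cl)C#C | starting material
3 | 7-O-(1,1-dimethylpropargyl)naringenin: 5-hydroxy-2-(4-hydroxyphenyl)-7-(2-methylbut-3-yn-2-yloxy)chroman-4-one, C2 racemic | O=C1CC(c2ccc(O)cc2)Oc2cc(OC(C)(C)C#C)cc(O)c12 | intermediate
4 | 5,4'-diacetate of 3: 5-acetoxy-2-(4-acetoxyphenyl)-7-(2-methylbut-3-yn-2-yloxy)chroman-4-one, C2 racemic | O=C1CC(c2ccc(OC(C)=O)cc2)Oc2cc(OC(C)(C)C#C)cc(OC(C)=O)c12 | intermediate
5 | 6-allenyl dienone: 5-acetoxy-2-(4-acetoxyphenyl)-6-(3-methylbuta-1,2-dienyl)-2,3-dihydro-4H-chromene-4,7(6H)-dione | O=C1CC(c2ccc(OC(C)=O)cc2)OC2=CC(=O)C(C=C=C(C)C)C(OC(C)=O)=C12 | intermediate (not isolated)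
6 | 6-allenyl phenol: 5-acetoxy-2-(4-acetoxyphenyl)-7-hydroxy-6-(3-methylbuta-1,2-dienyl)chroman-4-one | O=C1CC(c2ccc(OC(C)=O)cc2)Oc2cc(O)c(C=C=C(C)C)c(OC(C)=O)c12 | intermediate (not isolated)
7 | 6-ylidene quinone methide: 5-acetoxy-2-(4-acetoxyphenyl)-6-(3-methylbut-2-enylidene)-2,3-dihydro-4H-chromene-4,7(6H)-dione, vinyl group on the C7 side of the exocyclic double bond | O=C1CC(c2ccc(OC(C)=O)cc2)OC2=CC(=O)/C(=C\C=C(C)C)C(OC(C)=O)=C12 | intermediate (not isolated)
8 | linear pyranoflavanone diacetate: 5-acetoxy-8-(4-acetoxyphenyl)-2,2-dimethyl-7,8-dihydro-2H,6H-pyrano[3,2-g]chromen-6-one (2H-pyran fused at flavanone C6–C7, pyran oxygen = O7), C8 racemic | O=C1CC(c2ccc(OC(C)=O)cc2)Oc2cc3OC(C)(C)C=Cc3c(OC(C)=O)c12 | intermediate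
9 | 8-allenyl dienone: 5-acetoxy-2-(4-acetoxyphenyl)-8-(3-methylbuta-1,2-dienyl)-2,3-dihydro-4H-chromene-4,7(8H)-dione | O=C1CC(c2ccc(OC(C)=O)cc2)OC2=C1C(OC(C)=O)=CC(=O)C2C=C=C(C)C | intermediate (not isolated)
10 | 8-allenyl phenol: 5-acetoxy-2-(4-acetoxyphenyl)-7-hydroxy-8-(3-methylbuta-1,2-dienyl)chroman-4-one | O=C1CC(c2ccc(OC(C)=O)cc2)Oc2c(C=C=C(C)C)c(O)cc(OC(C)=O)c12 | intermediate (not isolated)
11 | 8-ylidene quinone methide: 5-acetoxy-2-(4-acetoxyphenyl)-8-(3-methylbut-2-enylidene)-2,3-dihydro-4H-chromene-4,7(8H)-dione, vinyl group on the C7 side of the exocyclic double bond | O=C1CC(c2ccc(OC(C)=O)cc2)OC2=C1C(OC(C)=O)=CC(=O)/C2=C\C=C(C)C | intermediate (not isolated)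
12 | angular pyranoflavanone diacetate: 5-acetoxy-2-(4-acetoxyphenyl)-8,8-dimethyl-2,3-dihydro-4H,8H-pyrano[2,3-h]chromen-4-one (2H-pyran fused at flavanone C7–C8, pyran oxygen = O7), C2 racemic | O=C1CC(c2ccc(OC(C)=O)cc2)Oc2c3C=CC(C)(C)Oc3cc(OC(C)=O)c12 | intermediate
13 | linear chromene oxide: (3R,4R)-3,4-epoxide of 8 (cis-fused oxirane on the former pyran olefin), C8 epimers | O=C1CC(c2ccc(OC(C)=O)cc2)Oc2cc3OC(C)(C)[C@@H]4O[C@@H]4c3c(OC(C)=O)c12 | intermediate
14 | angular chromene oxide: (9R,10R)-9,10-epoxide of 12 (cis-fused oxirane on the former pyran olefin), C2 epimers | O=C1CC(c2ccc(OC(C)=O)cc2)Oc2c3[C@H]4O[C@H]4C(C)(C)Oc3cc(OC(C)=O)c12 | intermediate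
15 | linear alcohol: (3R)-5-acetoxy-8-(4-acetoxyphenyl)-3-hydroxy-2,2-dimethyl-3,4,7,8-tetrahydro-2H,6H-pyrano[3,2-g]chromen-6-one, C8 epimers | O=C1CC(c2ccc(OC(C)=O)cc2)Oc2cc3OC(C)(C)[C@H](O)Cc3c(OC(C)=O)c12 | intermediate
16 | angular alcohol: (9R)-5-acetoxy-2-(4-acetoxyphenyl)-9-hydroxy-8,8-dimethyl-2,3,9,10-tetrahydro-4H,8H-pyrano[2,3-h]chromen-4-one, C2 epimers | O=C1CC(c2ccc(OC(C)=O)cc2)Oc2c3C[C@@H](O)C(C)(C)Oc3cc(OC(C)=O)c12 | intermediate
17 | linear free flavanone: 15 with both acetates removed (free 5-OH and 4'-OH, R carbinol), C8 epimers | O=C1CC(c2ccc(O)cc2)Oc2cc3OC(C)(C)[C@H](O)Cc3c(O)c12 | intermediate (not isolated)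
18 | angular free flavanone: 16 with both acetates removed (free 5-OH and 4'-OH, R carbinol), C2 epimers | O=C1CC(c2ccc(O)cc2)Oc2c3C[C@@H](O)C(C)(C)Oc3cc(O)c12 | intermediate (not isolated)
19 | CNP0300839.1: (E)-3-(4-hydroxyphenyl)-1-[(3R)-3,5,7-trihydroxy-2,2-dimethylchroman-6-yl]prop-2-en-1-one | CC1(C)Oc2cc(O)c(C(=O)/C=C/c3ccc(O)cc3)c(O)c2C[C@H]1O | target

Total step count: 9 numbered steps. Steps 3/4, 5/6 and 7/8 are each one flask operation on the regioisomer pair, which makes 6 laboratory operations.
Longest linear sequence: 6 steps (1, 2, 3, 5, 7, 9, or equally 1, 2, 4, 6, 8, 9).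

Steps most likely to fail

Step 9. The opening is an equilibrium that may stop short of completion. The chalcone may also re-close to the flavanones while the solution passes through the weakly basic range on acidification, and prolonged heating in alkali may cause retro-aldol loss of the aryl aldehyde. Recovered flavanone can simply be resubmitted. If that is not enough, the fallback traps the open form irreversibly and releases it under acid, where ring closure is slow. It sets out from the free flavanones 17 and 18, which are what re-closure returns (or which are liberated from 15 and 16 with K2CO3 in MeOH). These are heated with K2CO3 and chloromethyl methyl ether in acetone. Under these carbonate and alkyl halide conditions 5-hydroxyflavanones open, and the liberated phenoxide and the 4'-phenoxide are alkylated. The carbinol and one chelated ortho hydroxyl stay free, which should give the 7-O-methoxymethyl chalcone F1 and the 5-O-methoxymethyl chalcone F2 (chroman numbering), both carrying a 4-methoxymethoxy group on ring B. These stable E chalcones are purified and then treated with HCl in MeOH (rt to 40 °C), which cleaves the methoxymethyl acetals. The route is rejoined at 19.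

Step 5 (and its twin, step 6). The electron-rich benzylic oxirane may open or rearrange under traces of acid during reaction and isolation, and the substituent peri to the olefin may lower the facial selectivity. The fallback avoids the oxirane altogether. It sets out from the chromenes 8 and 12 and uses a Sharpless asymmetric dihydroxylation under base-free conditions: K2OsO2(OH)4 (cat.), (DHQ)2PYR, NMO, acetone/H2O, 0 °C, slow addition of the olefin. The ferricyanide/K2CO3 medium is avoided because it would strip the aryl acetates. The (DHQ)2PYR ligand is chosen because it is the one expected, by analogy with other 2,2-dimethylchromenes, to give the linear (3R,4R)-cis-diol F3 and the angular (9R,10R)-cis-diol F4. Ionic hydrogenation (Et3SiH, BF3·OEt2, CH2Cl2, −78 → −40 °C) should then remove only the ionisable benzylic hydroxyl and leave the R carbinol next to CMe2. The route is rejoined at 15 and 16; compounds 13 and 14 and steps 7 and 8 are bypassed.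

Step 1. Alkylation may also occur at the 4'-hydroxyl, including double alkylation, and the base may open ring C. The fallback protects first and alkylates last. It sets out from 1, which is peracetylated (Ac2O, pyridine) to naringenin triacetate F5. The 7-acetate, the most activated of the three, is removed chemoselectively by acyl transfer to thiophenol (PhSH, imidazole cat., N-methylpyrrolidone, 0 °C → rt) to give 5,4'-di-O-acetylnaringenin F6. Its single free hydroxyl is then propargylated with 2 under the copper conditions of step 1 (CuCl2·2H2O cat., DBU 1.05 equiv, MeCN, 0 °C). The route is rejoined at 4; compound 3 is bypassed.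

Further compounds
F1 | step 9 | 7-O-methoxymethyl chalcone: (E)-1-[(3R)-3,5-dihydroxy-7-(methoxymethoxy)-2,2-dimethylchroman-6-yl]-3-[4-(methoxymethoxy)phenyl]prop-2-en-1-one | CC1(C)Oc2cc(OCOC)c(C(=O)/C=C/c3ccc(OCOC)cc3)c(O)c2C[C@H]1O
F2 | step 9 | 5-O-methoxymethyl chalcone: (E)-1-[(3R)-3,7-dihydroxy-5-(methoxymethoxy)-2,2-dimethylchroman-6-yl]-3-[4-(methoxymethoxy)phenyl]prop-2-en-1-one | CC1(C)Oc2cc(O)c(C(=O)/C=C/c3ccc(OCOC)cc3)c(OCOC)c2C[C@H]1O
F3 | step 5 | linear (3R,4R)-cis-diol: 8 with cis hydroxyls on both former olefin carbons | O=C1CC(c2ccc(OC(C)=O)cc2)Oc2cc3OC(C)(C)[C@H](O)[C@H](O)c3c(OC(C)=O)c12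
F4 | step 5 | angular (9R,10R)-cis-diol: 12 with cis hydroxyls on both former olefin carbons | O=C1CC(c2ccc(OC(C)=O)cc2)Oc2c3[C@@H](O)[C@@H](O)C(C)(C)Oc3cc(OC(C)=O)c12
F5 | step 1 | naringenin triacetate: 5,7-diacetoxy-2-(4-acetoxyphenyl)chroman-4-one | O=C1CC(c2ccc(OC(C)=O)cc2)Oc2cc(OC(C)=O)cc(OC(C)=O)c12
F6 | step 1 | 5,4'-di-O-acetylnaringenin: 5-acetoxy-2-(4-acetoxyphenyl)-7-hydroxychroman-4-one | O=C1CC(c2ccc(OC(C)=O)cc2)Oc2cc(O)cc(OC(C)=O)c12
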